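**Retrosynthetic overview**
1. Plakortone N ⇐ O‑debenzylation ⇐ C5 quaternary centre made last, by methyl transfer to a bicyclic oxocarbenium ion from the 5‑methoxy ketal (methyl enters cis to C6a–O, anti to the angular methyl).
2. Bicyclic ketal ⇐ one flask from an acyclic ynoate: Lindlar reduction and lactonisation close the butenolide (ring 1), then a hemiketal oxa‑Michael addition closes the tetrahydrofuran (ring 2) and fixes C3a as cis‑fused.
3. Ynoate carrying the C6a stereocentre ⇐ metal‑free, chiral‑counteranion‑controlled Mukaiyama aldol of the terminal enolsilane of the chain methyl ketone with methyl 4‑oxopent‑2‑ynoate (all inputs achiral).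
4. Enolsilane ⇐ methyl ketone ⇐ acid ⇐ Cu‑catalysed coupling of 4‑(benzyloxy)benzyl Grignard with 12‑bromododecanoic acid; ynone ⇐ methyl propiolate + Weinreb amide.

Assumption: the IDPi enantiomer that gives the (4S)‑adduct 13 is identified in an initial screen (both antipodes are made from (R)‑ or (S)‑BINOL); it is written below as (S,S).

**Step 1**
Reactants: 1 4‑(benzyloxy)benzyl chloride; 2 12‑bromododecanoic acid
Product: 5 13‑[4‑(benzyloxy)phenyl]tridecanoic acid, via [4‑(benzyloxy)benzyl]magnesium chloride 3 (not isolated), via chloromagnesium 12‑bromododecanoate 4 (not isolated)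
Conditions: 1 (2.3 equiv), Mg, THF, 0 °C; add 2, then Li2CuCl4 (3 mol %), THF/NMP, −20 → 20 °C; 1 M HCl
Reagents that add atoms: none
Why: The first equivalent of 3 deprotonates 2 to the inert carboxylate 4, and the second couples with its primary bromide in a Cu‑catalysed sp3–sp3 Grignard cross‑coupling (Kochi type); no stereocentre.

**Step 2**
Reactants: 5 13‑[4‑(benzyloxy)phenyl]tridecanoic acid
Product: 6 14‑[4‑(benzyloxy)phenyl]tetradecan‑2‑one
Conditions: MeLi (2.3 equiv), Et2O/THF, 0 → 20 °C; inverse quench into 1 M HCl, 0 °C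
Reagents that add atoms: methyllithium, [Li]C
Why: MeLi adds to the lithium carboxylate to give a dilithium gem‑diolate that resists a second addition and releases the methyl ketone only on acidic quench (carboxylic acid → methyl ketone synthesis).

**Step 3**
Reactants: 6 14‑[4‑(benzyloxy)phenyl]tetradecan‑2‑one
Product: 8 ({14‑[4‑(benzyloxy)phenyl]tetradec‑1‑en‑2‑yl}oxy)trimethylsilane, via lithium 14‑[4‑(benzyloxy)phenyl]tetradec‑1‑en‑2‑olate 7 (not isolated)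
Conditions: TMSCl (1.5 equiv), then LDA (1.15 equiv), THF, −78 °C; Et3N, pentane, filter
Reagents that add atoms: chlorotrimethylsilane, C[Si](C)(C)Cl
Why: LDA removes a CH3 proton under kinetic control at −78 °C and the terminal enolate 7 is silylated on oxygen by the TMSCl already present (kinetic silyl enol ether formation); no stereocentre.

**Step 4**
Reactants: 9 methyl propiolate; 10 N‑methoxy‑N‑methylacetamide
Product: 12 methyl 4‑oxopent‑2‑ynoate, via methyl 3‑lithiopropiolate 11 (not isolated)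
Conditions: LiHMDS (1.05 equiv), THF, −78 °C; 10, −78 → −45 °C; cold 1 M HCl
Reagents that add atoms: none
Why: The lithium acetylide 11 acylates on the Weinreb amide and the chelated tetrahedral adduct survives until the quench, so no over‑addition occurs (Weinreb ketone synthesis); no stereocentre.

**Step 5**
Reactants: 8 ({14‑[4‑(benzyloxy)phenyl]tetradec‑1‑en‑2‑yl}oxy)trimethylsilane; 12 methyl 4‑oxopent‑2‑ynoate
Product: 13 methyl (4S)‑18‑[4‑(benzyloxy)phenyl]‑4‑methyl‑6‑oxo‑4‑[(trimethylsilyl)oxy]octadec‑2‑ynoate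
Conditions: 8 (1.2 equiv), (S,S)‑IDPi (N‑triflyl imidodiphosphorimidate from 3,3'‑diaryl‑BINOL, 2 mol %), toluene, −78 °C, 48 h; Et3N
Reagents that add atoms: none
Why: Proposed new method: a silylium‑based, counteranion‑directed Mukaiyama aldol of a ketone‑derived enolsilane with a conjugated ynone, in which the enolsilane silylates the IDPi, the silylium ion bound inside the confined chiral anion activates the ketone oxygen of 12 (more basic than the ester, flanked by a rod‑like alkynyl and a methyl group that the pocket can tell apart), the terminal enolsilane carbon attacks one face to form the C4–C5 bond and set C4 (S), and silyl transfer to the aldolate turns the catalyst over; the closest known reaction type is the IDPi‑catalysed Mukaiyama aldol of silyl ketene acetals with simple methyl ketones, not yet shown for ketone enolsilanes or ynone acceptors.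

**Step 6**
Reactants: 13 methyl (4S)‑18‑[4‑(benzyloxy)phenyl]‑4‑methyl‑6‑oxo‑4‑[(trimethylsilyl)oxy]octadec‑2‑ynoate
Product: 18 (3aS,6aS)‑5‑{12‑[4‑(benzyloxy)phenyl]dodecyl}‑5‑methoxy‑6a‑methyltetrahydrofuro[3,2‑b]furan‑2(3H)‑one (C5 epimer mixture), via methyl (2Z,4S)‑18‑[4‑(benzyloxy)phenyl]‑4‑methyl‑6‑oxo‑4‑[(trimethylsilyl)oxy]octadec‑2‑enoate 14 (not isolated), via methyl (2Z,4S)‑18‑[4‑(benzyloxy)phenyl]‑4‑hydroxy‑4‑methyl‑6‑oxooctadec‑2‑enoate 15 (not isolated), via (5S)‑5‑{14‑[4‑(benzyloxy)phenyl]‑2‑oxotetradecyl}‑5‑methylfuran‑2(5H)‑one 16 (not isolated), via (5S)‑5‑{14‑[4‑(benzyloxy)phenyl]‑2‑hydroxy‑2‑methoxytetradecyl}‑5‑methylfuran‑2(5H)‑one 17 (not isolated)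
Conditions: H2 (1 atm), Lindlar catalyst, quinoline (0.2 equiv), MeOH, 0 °C; filter; CSA (0.5 equiv), MeOH, 23 °C
Reagents that add atoms: methanol, CO
Why: Lindlar syn‑semihydrogenation gives Z‑enoate 14, acidic methanol cleaves the silyl ether (15), the Z‑γ‑hydroxy ester lactonises to butenolide 16, and the methanol hemiketal 17 closes the tetrahydrofuran by 5‑exo intramolecular oxa‑Michael addition, which can only give the cis‑fused ring and so sets C3a (S) from C6a (ketalisation/oxa‑Michael cascade).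

**Step 7**
Reactants: 18 (3aS,6aS)‑5‑{12‑[4‑(benzyloxy)phenyl]dodecyl}‑5‑methoxy‑6a‑methyltetrahydrofuro[3,2‑b]furan‑2(3H)‑one
Product: 19 (3aS,5S,6aS)‑5‑{12‑[4‑(benzyloxy)phenyl]dodecyl}‑5,6a‑dimethyltetrahydrofuro[3,2‑b]furan‑2(3H)‑one
Conditions: AlMe3 (4 equiv), CH2Cl2, −78 → 0 °C; aq. Rochelle salt
Reagents that add atoms: trimethylaluminium, C[Al](C)C
Why: AlMe3 ionises the ketal to the bicyclic oxocarbenium ion and transfers methyl (C‑glycosylation‑type substitution); by the inside‑attack model for five‑membered oxocarbenium ions, the envelope with C6a–O pseudoaxial and C6a–CH3 pseudoequatorial is attacked on the face cis to C6a–O and away from the angular methyl, giving (5S).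

**Step 8**
Reactants: 19 (3aS,5S,6aS)‑5‑{12‑[4‑(benzyloxy)phenyl]dodecyl}‑5,6a‑dimethyltetrahydrofuro[3,2‑b]furan‑2(3H)‑one
Product: 20 plakortone N, (3aS,5S,6aS)‑5‑[12‑(4‑hydroxyphenyl)dodecyl]‑5,6a‑dimethyltetrahydrofuro[3,2‑b]furan‑2(3H)‑one
Conditions: H2 (1 atm), 10 % Pd/C, EtOAc, 23 °C
Reagents that add atoms: none
Why: Hydrogenolysis of the benzyl aryl ether frees the phenol; the lactone, the ring ether and all three stereocentres are untouched.

**Compound list**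
1 | 4‑(benzyloxy)benzyl chloride | ClCc1ccc(OCc2ccccc2)cc1 | starting material
2 | 12‑bromododecanoic acid | OC(=O)CCCCCCCCCCCBr | starting material
3 | [4‑(benzyloxy)benzyl]magnesium chloride | Cl[Mg]Cc1ccc(OCc2ccccc2)cc1 | intermediate
4 | chloromagnesium 12‑bromododecanoate | BrCCCCCCCCCCCC(=O)O[Mg]Cl | intermediate
5 | 13‑[4‑(benzyloxy)phenyl]tridecanoic acid | OC(=O)CCCCCCCCCCCCc1ccc(OCc2ccccc2)cc1 | intermediate
6 | 14‑[4‑(benzyloxy)phenyl]tetradecan‑2‑one | CC(=O)CCCCCCCCCCCCc1ccc(OCc2ccccc2)cc1 | intermediate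
7 | lithium 14‑[4‑(benzyloxy)phenyl]tetradec‑1‑en‑2‑olate | [Li]OC(=C)CCCCCCCCCCCCc1ccc(OCc2ccccc2)cc1 | intermediate
8 | ({14‑[4‑(benzyloxy)phenyl]tetradec‑1‑en‑2‑yl}oxy)trimethylsilane | C=C(O[Si](C)(C)C)CCCCCCCCCCCCc1ccc(OCc2ccccc2)cc1 | intermediate
9 | methyl propiolate | C#CC(=O)OC | starting material
10 | N‑methoxy‑N‑methylacetamide | CC(=O)N(C)OC | starting material
11 | methyl 3‑lithiopropiolate | [Li]C#CC(=O)OC | intermediate
12 | methyl 4‑oxopent‑2‑ynoate | CC(=O)C#CC(=O)OC | intermediate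
13 | methyl (4S)‑18‑[4‑(benzyloxy)phenyl]‑4‑methyl‑6‑oxo‑4‑[(trimethylsilyl)oxy]octadec‑2‑ynoate | COC(=O)C#C[C@@](C)(O[Si](C)(C)C)CC(=O)CCCCCCCCCCCCc1ccc(OCc2ccccc2)cc1 | intermediate
14 | methyl (2Z,4S)‑18‑[4‑(benzyloxy)phenyl]‑4‑methyl‑6‑oxo‑4‑[(trimethylsilyl)oxy]octadec‑2‑enoate | COC(=O)/C=C\[C@@](C)(O[Si](C)(C)C)CC(=O)CCCCCCCCCCCCc1ccc(OCc2ccccc2)cc1 | intermediate
15 | methyl (2Z,4S)‑18‑[4‑(benzyloxy)phenyl]‑4‑hydroxy‑4‑methyl‑6‑oxooctadec‑2‑enoate | COC(=O)/C=C\[C@@](C)(O)CC(=O)CCCCCCCCCCCCc1ccc(OCc2ccccc2)cc1 | intermediate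
16 | (5S)‑5‑{14‑[4‑(benzyloxy)phenyl]‑2‑oxotetradecyl}‑5‑methylfuran‑2(5H)‑one | O=C1C=C[C@](C)(CC(=O)CCCCCCCCCCCCc2ccc(OCc3ccccc3)cc2)O1 | intermediate
17 | (5S)‑5‑{14‑[4‑(benzyloxy)phenyl]‑2‑hydroxy‑2‑methoxytetradecyl}‑5‑methylfuran‑2(5H)‑one (hemiketal, either configuration at the hemiketal carbon) | O=C1C=C[C@](C)(CC(O)(OC)CCCCCCCCCCCCc2ccc(OCc3ccccc3)cc2)O1 | intermediate
18 | (3aS,6aS)‑5‑{12‑[4‑(benzyloxy)phenyl]dodecyl}‑5‑methoxy‑6a‑methyltetrahydrofuro[3,2‑b]furan‑2(3H)‑one (C5 epimer mixture) | COC1(CCCCCCCCCCCCc2ccc(OCc3ccccc3)cc2)C[C@]2(C)OC(=O)C[C@@H]2O1 | intermediate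
19 | (3aS,5S,6aS)‑5‑{12‑[4‑(benzyloxy)phenyl]dodecyl}‑5,6a‑dimethyltetrahydrofuro[3,2‑b]furan‑2(3H)‑one | C[C@]1(CCCCCCCCCCCCc2ccc(OCc3ccccc3)cc2)C[C@]2(C)OC(=O)C[C@@H]2O1 | intermediate
20 | plakortone N, (3aS,5S,6aS)‑5‑[12‑(4‑hydroxyphenyl)dodecyl]‑5,6a‑dimethyltetrahydrofuro[3,2‑b]furan‑2(3H)‑one | C[C@]1(CCCCCCCCCCCCc2ccc(O)cc2)C[C@]2(C)OC(=O)C[C@@H]2O1 | target

**Step count**
Total steps: 8. Longest linear sequence: 7 (steps 1, 2, 3, 5, 6, 7, 8); step 4 is a one‑step side branch.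

**Three steps most likely to fail**

Step 5 (the proposed new aldol). The enolsilane may add in conjugate fashion to the ynoate, the catalyst may not separate methyl from alkynyl well enough, or the strong acid may protodesilylate 8. Fallback with known chemistry, setting out from 8 and returning at 18: a Cu(II)–bis(oxazoline)‑catalysed aldol of enolsilane 8 with methyl pyruvate ((S,S)‑t‑Bu‑box·Cu(OTf)2, THF, −78 °C; 1 M HCl), a reaction established for ketone enolsilanes with high ee, gives methyl (2S)‑16‑[4‑(benzyloxy)phenyl]‑2‑hydroxy‑2‑methyl‑4‑oxohexadecanoate F1. Ketalisation (HC(OMe)3, MeOH, CSA) gives methyl (2S)‑16‑[4‑(benzyloxy)phenyl]‑2‑hydroxy‑4,4‑dimethoxy‑2‑methylhexadecanoate F2. DIBAL‑H (CH2Cl2, −78 °C) gives (2S)‑16‑[4‑(benzyloxy)phenyl]‑2‑hydroxy‑4,4‑dimethoxy‑2‑methylhexadecanal F3. Wittig olefination with Ph3P=CHCO2Me in MeOH (Z‑selective for α‑oxygenated aldehydes) gives methyl (2Z,4S)‑18‑[4‑(benzyloxy)phenyl]‑4‑hydroxy‑6,6‑dimethoxy‑4‑methyloctadec‑2‑enoate F4, which lactonises to (5S)‑5‑{14‑[4‑(benzyloxy)phenyl]‑2,2‑dimethoxytetradecyl}‑5‑methylfuran‑2(5H)‑one F5. CSA in MeOH with 2 equiv of water then gives 18 through hemiketal 17.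

Step 6 (Lindlar/acid cascade). The hemiketal oxa‑Michael addition may stall at 16 under acid. Butenolide 16 is a β‑acyloxy ketone and can lose its carboxylate by elimination, which would erode C6a. The ketal can also aromatise to a furan on long exposure to acid. Fallback, setting out from 14 (isolated after the hydrogenation stage) and returning at 19: put the methyl group in before ring closure and close the ring with a tertiary alkoxide, the established base‑mediated endgame for this lactone family. MeLi/CeCl3 (THF, −78 °C) adds only to the ketone of 14 and gives methyl (2Z,4S)‑18‑[4‑(benzyloxy)phenyl]‑6‑hydroxy‑4,6‑dimethyl‑4‑[(trimethylsilyl)oxy]octadec‑2‑enoate F6 as both C6 epimers. TBAF (THF, 0 °C) gives the diol ester methyl (2Z,4S)‑18‑[4‑(benzyloxy)phenyl]‑4,6‑dihydroxy‑4,6‑dimethyloctadec‑2‑enoate F7, which lactonises to (5S)‑5‑{14‑[4‑(benzyloxy)phenyl]‑2‑hydroxy‑2‑methyltetradecyl}‑5‑methylfuran‑2(5H)‑one F8. DBU (CH2Cl2, 23 °C) closes the ring by oxa‑Michael addition to give 19 and its C5 epimer (3aS,5R,6aS)‑5‑{12‑[4‑(benzyloxy)phenyl]dodecyl}‑5,6a‑dimethyltetrahydrofuro[3,2‑b]furan‑2(3H)‑one F9, separated by chromatography. No ketone is present during the basic steps, so C6a cannot be lost; the cost is that the C6 addition is unselective and about half the material ends as F9.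

Step 7 (C5 methylation). The facial preference is predicted from a model, not from a precedent on this ring system, so methyl may enter from the convex face and give the C5 epimer. The tertiary oxocarbenium ion may also lose a proton to the enol ether and aromatise. Fallback, setting out from 12 and returning at 20: reverse the roles of the two C5 substituents so that the same facial preference delivers the chain instead of the methyl group. The step 5 aldol of 12 with commercial 2‑(trimethylsiloxy)propene gives methyl (4S)‑4‑methyl‑6‑oxo‑4‑[(trimethylsilyl)oxy]hept‑2‑ynoate F10. The step 6 conditions take it through methyl (2Z,4S)‑4‑methyl‑6‑oxo‑4‑[(trimethylsilyl)oxy]hept‑2‑enoate F11, methyl (2Z,4S)‑4‑hydroxy‑4‑methyl‑6‑oxohept‑2‑enoate F12, (5S)‑5‑methyl‑5‑(2‑oxopropyl)furan‑2(5H)‑one F13 and its hemiketal (5S)‑5‑(2‑hydroxy‑2‑methoxypropyl)‑5‑methylfuran‑2(5H)‑one F14 to (3aS,6aS)‑5‑methoxy‑5,6a‑dimethyltetrahydrofuro[3,2‑b]furan‑2(3H)‑one F15. Allyltrimethylsilane with TMSOTf (CH2Cl2, −78 °C) gives (3aS,5S,6aS)‑5‑allyl‑5,6a‑dimethyltetrahydrofuro[3,2‑b]furan‑2(3H)‑one F16. Cross‑metathesis (Grubbs II, CH2Cl2, 40 °C) with 1‑(benzyloxy)‑4‑(undec‑10‑en‑1‑yl)benzene F17 (from 4‑(benzyloxy)phenylmagnesium bromide and 11‑bromoundec‑1‑ene, Li2CuCl4) gives (3aS,5S,6aS)‑5‑{(2E)‑12‑[4‑(benzyloxy)phenyl]dodec‑2‑en‑1‑yl}‑5,6a‑dimethyltetrahydrofuro[3,2‑b]furan‑2(3H)‑one F18. H2 over Pd/C saturates the alkene and removes the benzyl group to give 20.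

**Further compounds**
F1 | step 5 | methyl (2S)‑16‑[4‑(benzyloxy)phenyl]‑2‑hydroxy‑2‑methyl‑4‑oxohexadecanoate | COC(=O)[C@@](C)(O)CC(=O)CCCCCCCCCCCCc1ccc(OCc2ccccc2)cc1
F2 | step 5 | methyl (2S)‑16‑[4‑(benzyloxy)phenyl]‑2‑hydroxy‑4,4‑dimethoxy‑2‑methylhexadecanoate | COC(=O)[C@@](C)(O)CC(OC)(OC)CCCCCCCCCCCCc1ccc(OCc2ccccc2)cc1
F3 | step 5 | (2S)‑16‑[4‑(benzyloxy)phenyl]‑2‑hydroxy‑4,4‑dimethoxy‑2‑methylhexadecanal | O=C[C@@](C)(O)CC(OC)(OC)CCCCCCCCCCCCc1ccc(OCc2ccccc2)cc1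
F4 | step 5 | methyl (2Z,4S)‑18‑[4‑(benzyloxy)phenyl]‑4‑hydroxy‑6,6‑dimethoxy‑4‑methyloctadec‑2‑enoate | COC(=O)/C=C\[C@@](C)(O)CC(OC)(OC)CCCCCCCCCCCCc1ccc(OCc2ccccc2)cc1
F5 | step 5 | (5S)‑5‑{14‑[4‑(benzyloxy)phenyl]‑2,2‑dimethoxytetradecyl}‑5‑methylfuran‑2(5H)‑one | O=C1C=C[C@](C)(CC(OC)(OC)CCCCCCCCCCCCc2ccc(OCc3ccccc3)cc2)O1
F6 | step 6 | methyl (2Z,4S)‑18‑[4‑(benzyloxy)phenyl]‑6‑hydroxy‑4,6‑dimethyl‑4‑[(trimethylsilyl)oxy]octadec‑2‑enoate (both C6 epimers) | COC(=O)/C=C\[C@@](C)(O[Si](C)(C)C)CC(C)(O)CCCCCCCCCCCCc1ccc(OCc2ccccc2)cc1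
F7 | step 6 | methyl (2Z,4S)‑18‑[4‑(benzyloxy)phenyl]‑4,6‑dihydroxy‑4,6‑dimethyloctadec‑2‑enoate (both C6 epimers) | COC(=O)/C=C\[C@@](C)(O)CC(C)(O)CCCCCCCCCCCCc1ccc(OCc2ccccc2)cc1
F8 | step 6 | (5S)‑5‑{14‑[4‑(benzyloxy)phenyl]‑2‑hydroxy‑2‑methyltetradecyl}‑5‑methylfuran‑2(5H)‑one (both carbinol epimers) | O=C1C=C[C@](C)(CC(C)(O)CCCCCCCCCCCCc2ccc(OCc3ccccc3)cc2)O1
F9 | step 6 | (3aS,5R,6aS)‑5‑{12‑[4‑(benzyloxy)phenyl]dodecyl}‑5,6a‑dimethyltetrahydrofuro[3,2‑b]furan‑2(3H)‑one | C[C@@]1(CCCCCCCCCCCCc2ccc(OCc3ccccc3)cc2)C[C@]2(C)OC(=O)C[C@@H]2O1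
F10 | step 7 | methyl (4S)‑4‑methyl‑6‑oxo‑4‑[(trimethylsilyl)oxy]hept‑2‑ynoate | COC(=O)C#C[C@@](C)(O[Si](C)(C)C)CC(C)=O
F11 | step 7 | methyl (2Z,4S)‑4‑methyl‑6‑oxo‑4‑[(trimethylsilyl)oxy]hept‑2‑enoate | COC(=O)/C=C\[C@@](C)(O[Si](C)(C)C)CC(C)=O
F12 | step 7 | methyl (2Z,4S)‑4‑hydroxy‑4‑methyl‑6‑oxohept‑2‑enoate | COC(=O)/C=C\[C@@](C)(O)CC(C)=O
F13 | step 7 | (5S)‑5‑methyl‑5‑(2‑oxopropyl)furan‑2(5H)‑one | O=C1C=C[C@](C)(CC(C)=O)O1
F14 | step 7 | (5S)‑5‑(2‑hydroxy‑2‑methoxypropyl)‑5‑methylfuran‑2(5H)‑one | O=C1C=C[C@](C)(CC(C)(O)OC)O1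
F15 | step 7 | (3aS,6aS)‑5‑methoxy‑5,6a‑dimethyltetrahydrofuro[3,2‑b]furan‑2(3H)‑one (C5 epimer mixture) | COC1(C)C[C@]2(C)OC(=O)C[C@@H]2O1
F16 | step 7 | (3aS,5S,6aS)‑5‑allyl‑5,6a‑dimethyltetrahydrofuro[3,2‑b]furan‑2(3H)‑one | C[C@]1(CC=C)C[C@]2(C)OC(=O)C[C@@H]2O1
F17 | step 7 | 1‑(benzyloxy)‑4‑(undec‑10‑en‑1‑yl)benzene | C=CCCCCCCCCCc1ccc(OCc2ccccc2)cc1
F18 | step 7 | (3aS,5S,6aS)‑5‑{(2E)‑12‑[4‑(benzyloxy)phenyl]dodec‑2‑en‑1‑yl}‑5,6a‑dimethyltetrahydrofuro[3,2‑b]furan‑2(3H)‑one | C[C@]1(C/C=C/CCCCCCCCCc2ccc(OCc3ccccc3)cc2)C[C@]2(C)OC(=O)C[C@@H]2O1
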